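**Plan**
- The retrosynthesis first cuts the allyl aryl ether bond between the C5 oxygen and C1' of the side chain. It then cuts the three lactone bonds C7a–C1, C3a–C3 and O2–C1 in one operation, leading back to an aryne, tert-butyl isocyanide and formaldehyde.
- Enabling feature: C1 and C3 of the lactone ring sit on the neighbouring benzene carbons C7a and C3a, and the other neighbour of C3a is the oxygen-bearing C4. An aryne across C3a–C7a that carries this oxygen takes a nucleophile at C7a and an electrophile at C3a.
- Forward: the benzene ring is bought with the C4/C5/C6 oxygen pattern in place. Its formyl group is exchanged for a triflate with an ortho trimethylsilyl group, and the lactone ring (the only ring made) closes in the aryne coupling.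
- The side chain comes from farnesol by terminal Markovnikov hydration (bromohydrin, then radical debromination) and conversion to the allylic bromide. It is joined last, at the more acidic C5 phenol.
- Stereochemistry: the target has no stereocentre. The 2E,6E geometry is bought with farnesol and no step touches it.

Key step: step 5

Assumption: monomeric formaldehyde is handled as a cold THF solution made by cracking dry paraformaldehyde, and commercial (2E,6E)-farnesol is taken as geometrically pure.

**Route**

Step 1
Reactants: 1 2,3-dihydroxy-4-methoxybenzaldehyde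
Product: 2 2,3-bis(benzyloxy)-4-methoxybenzaldehyde
Conditions: BnBr (2.5 equiv), K2CO3, DMF, 60 °C
Reagents that add atoms: benzyl bromide, BrCc1ccccc1
Why: Williamson ether synthesis, in which excess benzyl bromide and carbonate in warm DMF should alkylate both phenols, the hydrogen-bonded 2-OH included, and leave the aldehyde alone.

Step 2
Reactants: 2 2,3-bis(benzyloxy)-4-methoxybenzaldehyde
Product: 4 2,3-bis(benzyloxy)-4-methoxyphenol, via aryl formate 3 (not isolated)
Conditions: mCPBA, CH2Cl2, 0 °C → rt; NaHCO3 wash; then K2CO3 (cat.), MeOH, rt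
Reagents that add atoms: mCPBA, OOC(=O)c1cccc(Cl)c1
Why: Baeyer–Villiger oxidation in its Dakin-type form, in which the aryl group with ortho and para alkoxy donors migrates in preference to hydride and the resulting formate is cleaved by mild methanolysis that benzyl ethers tolerate.

Step 3
Reactants: 4 2,3-bis(benzyloxy)-4-methoxyphenol
Product: 5 2,3-bis(benzyloxy)-6-bromo-4-methoxyphenol
Conditions: NBS (1.0 equiv), i-Pr2NH (10 mol%), CH2Cl2, 0 °C
Reagents that add atoms: N-bromosuccinimide, O=C1CCC(=O)N1Br
Why: Amine-catalysed ortho-selective electrophilic bromination of a phenol, where the free OH is the strongest donor, its para position carries OMe and one ortho position carries OBn, so bromine should enter at C6.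

Step 4
Reactants: 5 2,3-bis(benzyloxy)-6-bromo-4-methoxyphenol
Product: 8 2,3-bis(benzyloxy)-4-methoxy-6-(trimethylsilyl)phenyl trifluoromethanesulfonate, via aryl trimethylsilyl ether 6 (not isolated), via lithium 2-silylphenoxide 7 (not isolated)
Conditions: HMDS, THF, 70 °C, then evaporation; n-BuLi, THF, −100 → −78 °C; Tf2O, −100 → −78 °C
Reagents that add atoms: hexamethyldisilazane, C[Si](C)(C)N[Si](C)(C)C; trifluoromethanesulfonic anhydride, O=S(=O)(OS(=O)(=O)C(F)(F)F)C(F)(F)F
Why: Standard one-pot preparation of a 2-(trimethylsilyl)aryl triflate by O-silylation, bromine–lithium exchange with anionic 1,3 O→C silyl shift (retro-Brook rearrangement) and O-triflation of the phenoxide, the exchange at −100 °C being faster than lithiation of the benzylic ether positions.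

Step 5
Reactants: 8 2,3-bis(benzyloxy)-4-methoxy-6-(trimethylsilyl)phenyl trifluoromethanesulfonate; 9 tert-butyl isocyanide; 10 formaldehyde
Product: 12 (Z)-N-tert-butyl-4,5-bis(benzyloxy)-6-methoxyisobenzofuran-1(3H)-imine, via 3-alkoxyaryne 11 (not isolated)
Conditions: KF, 18-crown-6, THF, −20 → 0 °C; 8 added slowly to 9 (2 equiv) and 10 (excess, cold THF solution)
Reagents that add atoms: none
Why: Fluoride removes the silyl group and triflate leaves to give aryne 11; the isocyanide carbon adds to the aryne carbon remote from the benzyloxy group, the aryl anion formed next to that oxygen adds to formaldehyde, and the alkoxide attacks the nitrilium carbon. The closest known reaction type is the three-component coupling of arynes, isocyanides and aldehydes to N-substituted 1-iminoisobenzofurans; formaldehyde is its smallest and least tested aldehyde partner, so it is used as the monomer in excess, cold, with slow release of the aryne. The five-membered ring closes by 5-exo-dig attack of oxygen on the C≡N+ carbon, forming C7a–C1, C3a–C3 and O2–C1 in one flask. No stereocentre is formed, and the Z geometry of the imine (tert-butyl turned away from the arene) is lost in the next step. The step needs attack of the isocyanide at the future C7a only; the inductively withdrawing C4 benzyloxy group secures this by distorting the aryne so that the distal carbon is the more electrophilic and the negative charge develops on the carbon ortho to oxygen.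

Step 6
Reactants: 12 (Z)-N-tert-butyl-4,5-bis(benzyloxy)-6-methoxyisobenzofuran-1(3H)-imine
Product: 13 4,5-bis(benzyloxy)-6-methoxyisobenzofuran-1(3H)-one
Conditions: 1 M aq. HCl, THF, rt; NaHCO3 work-up
Reagents that add atoms: water, O
Why: Acid hydrolysis of a cyclic imidate, in which the protonated tetrahedral intermediate expels the amine and not the ring alkoxide at low pH, so the lactone should form and not a hydroxy amide, with the benzyl ethers untouched.

Step 7
Reactants: 13 4,5-bis(benzyloxy)-6-methoxyisobenzofuran-1(3H)-one
Product: 14 4,5-dihydroxy-6-methoxyisobenzofuran-1(3H)-one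
Conditions: H2 (1 atm), 10% Pd/C, EtOAc–MeOH, rt
Reagents that add atoms: none
Why: Catalytic hydrogenolysis of benzyl aryl ethers, which at 1 atm and room temperature should be much faster than cleavage of the lactone C3–O bond of a phthalide.

Step 8
Reactants: 15 (2E,6E)-farnesol
Product: 16 (2E,6E)-farnesyl acetate
Conditions: Ac2O, pyridine, DMAP (cat.), CH2Cl2, 0 °C → rt
Reagents that add atoms: acetic anhydride, CC(=O)OC(C)=O
Why: DMAP-catalysed acylation of a primary alcohol, which masks the hydroxyl and lowers the electron density of the 2,3-alkene before the bromonium step.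

Step 9
Reactants: 16 (2E,6E)-farnesyl acetate
Product: 17 (2E,6E)-10-bromo-11-hydroxy-3,7,11-trimethyldodeca-2,6-dien-1-yl acetate (racemic)
Conditions: NBS (1.1 equiv), THF–H2O, 0 °C
Reagents that add atoms: N-bromosuccinimide, O=C1CCC(=O)N1Br; water, O
Why: Terminal-selective bromohydrin formation of a polyprenyl acetate in a highly aqueous medium, where the coiled chain exposes the 10,11-alkene and water opens the bromonium ion at the tertiary carbon (Markovnikov), the racemic C10 centre being removed in the next step.

Step 10
Reactants: 17 (2E,6E)-10-bromo-11-hydroxy-3,7,11-trimethyldodeca-2,6-dien-1-yl acetate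
Product: 18 (2E,6E)-11-hydroxy-3,7,11-trimethyldodeca-2,6-dien-1-yl acetate
Conditions: Bu3SnH, AIBN (cat.), toluene, 80 °C
Reagents that add atoms: none
Why: Radical-chain reductive dehalogenation with Bu3SnH, in which the secondary C10 radical has only disfavoured 4-exo or 5-endo cyclisation paths onto the 6,7-alkene and does not lose the neighbouring hydroxyl, so simple hydrogen transfer should prevail.

Step 11
Reactants: 18 (2E,6E)-11-hydroxy-3,7,11-trimethyldodeca-2,6-dien-1-yl acetate
Product: 19 (2E,6E)-3,7,11-trimethyldodeca-2,6-diene-1,11-diol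
Conditions: K2CO3 (cat.), MeOH, rt
Reagents that add atoms: none
Why: Base-catalysed transesterification (Zemplén-type methanolysis) of a primary acetate, to which the alkenes and the tertiary alcohol are inert.

Step 12
Reactants: 19 (2E,6E)-3,7,11-trimethyldodeca-2,6-diene-1,11-diol
Product: 20 (6E,10E)-12-bromo-2,6,10-trimethyldodeca-6,10-dien-2-ol
Conditions: CBr4, PPh3, CH2Cl2, −20 → 0 °C; used without storage
Reagents that add atoms: carbon tetrabromide, BrC(Br)(Br)Br
Why: Appel reaction, in which only the primary allylic alcohol forms an alkoxyphosphonium ion that bromide can displace by SN2, so the hindered tertiary alcohol should survive and the E geometry is kept without allylic transposition.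

Step 13
Reactants: 14 4,5-dihydroxy-6-methoxyisobenzofuran-1(3H)-one; 20 (6E,10E)-12-bromo-2,6,10-trimethyldodeca-6,10-dien-2-ol
Product: 21 farnesylemefuranone E, 4-hydroxy-5-{[(2E,6E)-11-hydroxy-3,7,11-trimethyldodeca-2,6-dien-1-yl]oxy}-6-methoxyisobenzofuran-1(3H)-one
Conditions: KHCO3 (1.5 equiv), 20 (1.0 equiv), degassed DMF, rt → 40 °C
Reagents that add atoms: none
Why: Williamson ether synthesis under weak base, where the C5 hydroxyl, para to the lactone carbonyl and thus the more acidic phenol, should be ionised selectively and displace the primary allylic bromide by SN2, while the C4 hydroxyl, the tertiary alcohol and the lactone stay as they are.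

**Compound list**
1 | 2,3-dihydroxy-4-methoxybenzaldehyde | COc1ccc(C=O)c(O)c1O | starting material
2 | 2,3-bis(benzyloxy)-4-methoxybenzaldehyde | COc1ccc(C=O)c(OCc2ccccc2)c1OCc1ccccc1 | intermediate
3 | 2,3-bis(benzyloxy)-4-methoxyphenyl formate | COc1ccc(OC=O)c(OCc2ccccc2)c1OCc1ccccc1 | intermediate
4 | 2,3-bis(benzyloxy)-4-methoxyphenol | COc1ccc(O)c(OCc2ccccc2)c1OCc1ccccc1 | intermediate
5 | 2,3-bis(benzyloxy)-6-bromo-4-methoxyphenol | COc1cc(Br)c(O)c(OCc2ccccc2)c1OCc1ccccc1 | intermediate
6 | [2,3-bis(benzyloxy)-6-bromo-4-methoxyphenoxy]trimethylsilane | COc1cc(Br)c(O[Si](C)(C)C)c(OCc2ccccc2)c1OCc1ccccc1 | intermediate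
7 | lithium 2,3-bis(benzyloxy)-4-methoxy-6-(trimethylsilyl)phenoxide | COc1cc([Si](C)(C)C)c([O-])c(OCc2ccccc2)c1OCc1ccccc1.[Li+] | intermediate
8 | 2,3-bis(benzyloxy)-4-methoxy-6-(trimethylsilyl)phenyl trifluoromethanesulfonate | COc1cc([Si](C)(C)C)c(OS(=O)(=O)C(F)(F)F)c(OCc2ccccc2)c1OCc1ccccc1 | intermediate
9 | tert-butyl isocyanide | CC(C)(C)[N+]#[C-] | starting material
10 | formaldehyde (monomer, cracked from paraformaldehyde) | C=O | starting material
11 | 3,4-bis(benzyloxy)-5-methoxybenzyne | COC1=CC#CC(OCc2ccccc2)=C1OCc1ccccc1 | intermediate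
12 | (Z)-N-tert-butyl-4,5-bis(benzyloxy)-6-methoxyisobenzofuran-1(3H)-imine | CC(C)(C)/N=C1\OCc2c(OCc3ccccc3)c(OCc3ccccc3)c(OC)cc21 | intermediate
13 | 4,5-bis(benzyloxy)-6-methoxyisobenzofuran-1(3H)-one | COc1cc2c(c(OCc3ccccc3)c1OCc1ccccc1)COC2=O | intermediate
14 | 4,5-dihydroxy-6-methoxyisobenzofuran-1(3H)-one | COc1cc2c(c(O)c1O)COC2=O | intermediate
15 | (2E,6E)-farnesol | CC(C)=CCC/C(C)=C/CC/C(C)=C/CO | starting material
16 | (2E,6E)-farnesyl acetate | CC(=O)OC/C=C(\C)CC/C=C(\C)CCC=C(C)C | intermediate
17 | (2E,6E)-10-bromo-11-hydroxy-3,7,11-trimethyldodeca-2,6-dien-1-yl acetate (racemic) | CC(=O)OC/C=C(\C)CC/C=C(\C)CCC(Br)C(C)(C)O | intermediate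
18 | (2E,6E)-11-hydroxy-3,7,11-trimethyldodeca-2,6-dien-1-yl acetate | CC(=O)OC/C=C(\C)CC/C=C(\C)CCCC(C)(C)O | intermediate
19 | (2E,6E)-3,7,11-trimethyldodeca-2,6-diene-1,11-diol | OC/C=C(\C)CC/C=C(\C)CCCC(C)(C)O | intermediate
20 | (6E,10E)-12-bromo-2,6,10-trimethyldodeca-6,10-dien-2-ol | BrC/C=C(\C)CC/C=C(\C)CCCC(C)(C)O | intermediate
21 | farnesylemefuranone E, 4-hydroxy-5-{[(2E,6E)-11-hydroxy-3,7,11-trimethyldodeca-2,6-dien-1-yl]oxy}-6-methoxyisobenzofuran-1(3H)-one | COc1cc2c(c(O)c1OC/C=C(\C)CC/C=C(\C)CCCC(C)(C)O)COC2=O | target

**Totals**
Total step count: 13. Longest linear sequence: 8 steps (steps 1–7 and step 13, from compound 1); the side-chain branch from farnesol is 6 steps (steps 8–12 and step 13).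

**Steps most likely to fail**

1. Step 5. Fluoride may oligomerise the formaldehyde, or the aryne may be consumed by formaldehyde or by protonation of the aryl anion before the three components have combined, so that little of the cyclic imidate forms. The fallback gives up the aryne and keeps the formyl carbon of the starting aldehyde as C3. It sets out from 2, which is masked in the flask as its lithium α-amino alkoxide with lithium N,N,N'-trimethylethylenediamide. Directed ortho-lithiation with n-BuLi then takes place at the only free position next to the masked formyl group. Carboxylation with CO2 and acidic work-up should give 3,4-bis(benzyloxy)-2-formyl-5-methoxybenzoic acid F1. Reduction of its aldehyde with NaBH4 in MeOH and acidification closes the lactone, and the route is rejoined at 13.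

2. Step 13. Ionisation and alkylation may not discriminate fully between the two phenols, leading to ether formation at the C4 oxygen or at both oxygens, and the free catechol may oxidise in the basic medium. The fallback sets out from 14 and blocks the C4 oxygen. Ac2O and pyridine give 6-methoxy-1-oxo-1,3-dihydroisobenzofuran-4,5-diyl diacetate F2. One equivalent of pyrrolidine in CH2Cl2 at 0 °C removes the more activated acetate para to the lactone carbonyl and gives 5-hydroxy-6-methoxy-1-oxo-1,3-dihydroisobenzofuran-4-yl acetate F3. Mitsunobu etherification of F3 with diol 19 (PPh3, DIAD, THF, 0 °C; the tertiary alcohol does not react) gives 5-{[(2E,6E)-11-hydroxy-3,7,11-trimethyldodeca-2,6-dien-1-yl]oxy}-6-methoxy-1-oxo-1,3-dihydroisobenzofuran-4-yl acetate F4. Methanolysis with K2CO3 in MeOH at 0 °C then rejoins the route at 21.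

3. Step 3. Bromination may go partly to C5 (ortho to the methoxy group), or the electron-rich phenol may be over-brominated or oxidised. The fallback avoids halogen altogether and also bypasses the lithiation and silyl shift of step 4. It sets out from 4, which with isopropyl isocyanate and Et3N gives 2,3-bis(benzyloxy)-4-methoxyphenyl N-isopropylcarbamate F5. Carbamate-directed ortho-lithiation (TMSOTf and TMEDA for N-silylation in the flask, then n-BuLi and TMEDA at −78 °C) and a TMSCl quench give 2,3-bis(benzyloxy)-4-methoxy-6-(trimethylsilyl)phenyl N-isopropylcarbamate F6. Cleavage of the carbamate with DBU and Et2NH in MeCN and triflation of the phenoxide with PhNTf2 in the same flask rejoin the route at 8.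

Further compounds
F1 | step 5 | 3,4-bis(benzyloxy)-2-formyl-5-methoxybenzoic acid | COc1cc(C(=O)O)c(C=O)c(OCc2ccccc2)c1OCc1ccccc1
F2 | step 13 | 6-methoxy-1-oxo-1,3-dihydroisobenzofuran-4,5-diyl diacetate | COc1cc2c(c(OC(C)=O)c1OC(C)=O)COC2=O
F3 | step 13 | 5-hydroxy-6-methoxy-1-oxo-1,3-dihydroisobenzofuran-4-yl acetate | COc1cc2c(c(OC(C)=O)c1O)COC2=O
F4 | step 13 | 5-{[(2E,6E)-11-hydroxy-3,7,11-trimethyldodeca-2,6-dien-1-yl]oxy}-6-methoxy-1-oxo-1,3-dihydroisobenzofuran-4-yl acetate | COc1cc2c(c(OC(C)=O)c1OC/C=C(\C)CC/C=C(\C)CCCC(C)(C)O)COC2=O
F5 | step 3 | 2,3-bis(benzyloxy)-4-methoxyphenyl N-isopropylcarbamate | COc1ccc(OC(=O)NC(C)C)c(OCc2ccccc2)c1OCc1ccccc1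
F6 | step 3 | 2,3-bis(benzyloxy)-4-methoxy-6-(trimethylsilyl)phenyl N-isopropylcarbamate | COc1cc([Si](C)(C)C)c(OC(=O)NC(C)C)c(OCc2ccccc2)c1OCc1ccccc1
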